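1. The easy step came first: I took logarithms of the first readings, all at 6.9 min.

| setting | maple | ash | birch | larch |
|---|---|---|---|---|
| starting material | 300 mM | 300 mM | 900 mM | 600 mM |
| coupling partner | 360 mM | 540 mM | 360 mM | 720 mM |
| time |  |  |  | 55 min |

- maple run (time / min: [product] / mM): 6.9: 83.1; 14: 143.2; 21: 185.3; 28: 215.8; 34: 231.9; 41: 246.2; 48: 254.7; 55: 261.3
- ash run (time / min: [product] / mM): 6.9: 99.1; 14: 171.5; 21: 219.1; 28: 249.2; 34: 261.9; 41: 274.0; 48: 277.6; 55: 280.7
- birch run (time / min: [product] / mM): 6.9: 147.1; 14: 248.4; 21: 304.5; 28: 333.6; 34: 346.0; 41: 351.7; 48: 358.0; 55: 358.5

(each reading ± 0.9 mM)

1. how the opening rate goes with [starting material] round the charge of the maple run: the exponent of the rate at two percent of starting material gone to product (one fixed amount of product, the same in the runs compared)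
2. how the opening rate goes with [coupling partner] round the charge of the maple run: the exponent of the rate at two percent of starting material gone to product
3. product in the larch run at 55 min, as a share of the starting material charged

- Overall: starting material + coupling partner -> product.
- Constant volume, constant temperature.
- Bound and free are read together.
- "The second partner" is coupling partner.
- An order is taken over about fifteen percent of the charge, up and down.

2. Birch against maple gave 0.520 for c(starting material). This is the log slope: the logarithm of the ratio of two first readings over the logarithm of the ratio of the charges that differ. Ash against maple gave 0.434 for c(coupling partner). These readings share one time, not one amount of product, so I took the slopes as estimates of the orders.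

3. For whoever takes over: the larch flask holds starting material, the limiting reagent, and coupling partner, with twice the maple charge of each.

4. For larch, the slopes put the opening rate at 1.94 times that of maple. So I expected larch to keep the maple share at 55 min, 87.1%, which means c(product) near 523 mM when you arrive.

5. Do not top up either partner. My reckoning needs the ratio of coupling partner to starting material, 1.20, which larch shares with maple.

6. The forecast differed from me: 0.7 for starting material, 0.45 for coupling partner and 90.5% for larch. Its grounds: “This suggests saturation or sequestration by both partners.”

7. The flask gave 0.49, 0.50 and 91.3%, the last above my share.

    starting material ⇌ intermediate (0.3708 /min, 1.674 /min)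
    intermediate + coupling partner → product (5.340 /M/min)
    starting material → decomposed substrate (0.01398 /min)
    2 starting material ⇌ idle substrate dimer, settled at all times (20.60 /M)

The forecast parted from the flask on starting material. Round the maple charge the order stood at 0.49 because pairs of starting material were parked as idle substrate dimer. The same maple charge with that parking taken away has order 0.69. For the birch charge, 900 mM against 300 mM, my log slope gives a factor of 1.77 at one time, and the rate of the birch run over that of the maple run, at one amount of product, is 1.6.

The earlier runs and the new flask stem from a simulated flask with made-up constants.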